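Target: (2S)-2-[3,4-dihydroxy-5-(3-methylbut-2-enyl)phenyl]-5,7-dihydroxy-8-(3-methylbut-2-enyl)chroman-4-one (13). Ring B is numbered here with the prenyl group at C3' and the hydroxyls at C4' and C5'.

## Analysis of the target

Compound 13 is a flavanone: a phloroglucinol-type ring A fused to the dihydropyranone ring C, which carries the catechol ring B at C2. The only stereocenter is C2 (S), so there is no relative stereochemistry to control. C2 is benzylic, β to the C4 carbonyl and bonded to the ring oxygen O1, so base (retro-oxa-Michael opening of ring C, or quinone methide formation from a 4'-phenoxide) and strong acid can both erase it. The sensitive groups are the two trisubstituted prenyl olefins, each beside a phenolic hydroxyl that adds to it under protic acid to give a chroman, the air-sensitive catechol, and the nucleophilic free carbon C6. The difficulty is regiochemical: one prenyl group must reach C8 and not the equally activated C6, the other a ring B carbon next to oxygen, and the catechol must form beside that prenyl group, all without disturbing C2. The strategy rests on the fixed relation of each prenylated carbon to a phenolic oxygen: C8 is para to O5 on ring A and C3' is ortho to O4' on ring B. Each aryl–prenyl bond can therefore be made by intramolecular transfer of a five-carbon unit from that oxygen. Without the two prenyl groups and O5', the structure is (2S)-naringenin 1, which supplies rings A, B and C, three hydroxyls and the C2 configuration.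

## Retrosynthetic reasoning

13 from 12: the O7–Si bond is cut last. Keeping the most acidic phenol silylated to the end protects ring A during the oxidation of ring B and prevents chroman formation at the C8 prenyl group. The forward step is a buffered desilylation that needs neither free base nor strong acid.

12 from 10: the C5'–O bond is disconnected through ortho-quinone 11. In 10 the prenyl group already occupies C3', so C5' is the single free carbon ortho to the ring B phenol, and a hypervalent iodine oxidant that delivers oxygen from the phenol has one site only. Oxidising before the prenyl transfer would give a catechol whose two oxygens could not be told apart for allylation. The forward step must oxidise only ring B (the 5-OH of ring A is chelated to the C4 carbonyl on an acylated ring) and reduce 11 before it can tautomerise.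

10 from 7: the two aryl–prenyl bonds, C8–CH2 and C3'–CH2, are cut back to allyl aryl ethers. These are the bonds that [3,3] shifts form ortho and para to oxygen, so the regiochemistry becomes intramolecular. Direct electrophilic prenylation of a flavanone would give C6/C8 and O-alkylated mixtures. On ring A the group reaches C8 after two consecutive shifts, which restore the normal prenyl connectivity, so O5 carries an ordinary prenyl ether. On ring B a single shift inverts the allyl unit, so O4' must carry the tertiary 2-methylbut-3-en-2-yl group. The forward step must relay the ring A group from C6 on to C8 and must stay neutral.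

7 from 5 and prenol 6: the O5–CH2 bond. The chelated 5-OH is the least reactive hydroxyl, so it is alkylated last, when it is the only free one, by a redox condensation that uses no base.

5 from 2 and carbonate 4 (4 from alcohol 3): the O4'–C(tertiary) bond. A tertiary allyl aryl ether cannot be made by direct displacement; it is made through a π-allyl complex of zerovalent palladium generated from 4. The forward step must attack at the substituted allyl terminus, and only at O4'.

2 from 1: the O7–Si bond. The 7-OH is the most acidic hydroxyl of 1 and the 5-OH is chelated, so one equivalent of silylating agent should find O7.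

## Alternatives that were turned down

Alternative 1: Ring C is cut at C3–C4 and O1–C2, giving the ring A acetal A2 and the ring B styrene A3. In the forward sense a chiral Brønsted acid ionises A2, and the resulting cationic heterodiene adds A3 in a [4+2] sense to give the 2,4-cis 4-methoxyflavan A1. In its favour, it is convergent, it forms ring C and sets C2 in one catalytic step, it gives either enantiomer, and the prenyl positions are fixed in the fragments, so no C6/C8 question arises. On these points it is stronger than the chosen route. Against it, both fragments must be prenylated beforehand, and A2 poses the same C-prenylation problem on a trioxygenated arene. A1 is at the wrong oxidation level at C4, so ether cleavage and oxidation follow, and the C4 center just made is destroyed. The cationic conditions meet two nucleophilic prenyl olefins and acid-labile acetals. The four methoxymethyl groups must finally be removed with protic acid beside prenyl groups, which invites chroman formation and C2 epimerisation. The chosen route is far shorter, and it draws C2 from the chiral pool and keeps every step neutral.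

Alternative 2: The C4–C4a bond is cut, leading to the acid A5. Its activation and intramolecular Friedel–Crafts acylation would close ring C to the tetrasilyl ether A4, one deprotection away from 13. In its favour, the ring closure can occur at one carbon only, and all oxygens and both prenyl groups are in place, so neither a rearrangement nor a late oxidation is needed. That regiochemical certainty is greater than in the chosen route. Against it, an activated β-aryloxy acid readily loses the phenoxide by β-elimination. The benzylic C–O bond, para to a silyloxy group, ionises under acylation conditions, so C2 is at risk. The acidic medium also threatens the prenyl olefins and aryl silyl ethers. A5 itself needs two separately prenylated arenes and an enantioselective C–O bond to a hindered phenol. The chosen route reaches the same skeleton in six linear steps with the stereocenter never at risk of being formed wrongly.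

Alternative 3: Ring A is built on a chiral dihydropyranone. Irradiation of the diazo ketone A7 triggers Wolff rearrangement, then ketene–alkyne [2+2] addition with the silyloxyalkyne A8, four-electron ring opening and six-electron ring closure give the phenol A6. In its favour, the C8 prenyl group, the free 5-OH and the silylated O7 arise with complete regiocontrol, and the ring B oxygens are present from the start. On regiocontrol it is stronger than the chosen route. Against it, A7 needs an asymmetric synthesis of the 2-aryl dihydropyranone, a prenylated ring B aldehyde and a diazo transfer. The carbene has an allylic CH2 next to it that can undergo a 1,2-hydrogen shift instead of the Wolff step. The enone chromophore and the prenyl olefins are exposed to light. The final acetal removal again needs acid beside prenyl groups. The chosen route replaces this long and partly unprecedented sequence with two known sigmatropic shifts on an intact natural skeleton.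

Key step: step 5

Assumption: (2S)-naringenin 1 is bought in high enantiomeric purity and checked by chiral HPLC before use, since C2 is carried through unchanged and the purity of 13 can be no better than that of 1.

## Route

Step 1
Reactants: 1 (2S)-naringenin
Product: 2 (2S)-7-(tert-butyldimethylsilyloxy)-5-hydroxy-2-(4-hydroxyphenyl)chroman-4-one
Conditions: TBSCl (1.05 equiv), i-Pr2NEt (1.1 equiv), DMF, −20 → 0 °C
Reagents that add atoms: tert-butyldimethylsilyl chloride, CC(C)(C)[Si](C)(C)Cl
Why: Phenol O-silylation; the 7-OH is para to the C4 carbonyl (a vinylogous acid, clearly more acidic than the isolated 4'-phenol), so one equivalent of hindered amine should generate and silylate the 7-phenoxide, while the 5-OH stays locked in its hydrogen bond to the carbonyl. The base is weak and the temperature low, so ring C should not open.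

Step 2
Reactants: 3 2-methylbut-3-en-2-ol
Product: 4 tert-butyl 2-methylbut-3-en-2-yl carbonate
Conditions: n-BuLi, THF, −78 → 0 °C; Boc2O, 0 °C → rt
Reagents that add atoms: di-tert-butyl dicarbonate, CC(C)(C)OC(=O)OC(=O)OC(C)(C)C
Why: O-acylation of the lithium alkoxide of a tertiary allylic alcohol with the dicarbonate, the standard preparation of tertiary allylic carbonates.

Step 3
Reactants: 2 (2S)-7-(tert-butyldimethylsilyloxy)-5-hydroxy-2-(4-hydroxyphenyl)chroman-4-one; 4 tert-butyl 2-methylbut-3-en-2-yl carbonate
Product: 5 (2S)-7-(tert-butyldimethylsilyloxy)-5-hydroxy-2-[4-(2-methylbut-3-en-2-yloxy)phenyl]chroman-4-one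
Conditions: 4 (1.5 equiv), Pd(PPh3)4 (5 mol %), THF, 0 °C
Reagents that add atoms: none
Why: Decarboxylative allylic etherification of Tsuji–Trost type; zerovalent palladium ionises 4, the tert-butoxide released deprotonates the 4'-phenol, and the phenoxide attacks the more substituted terminus of the 1,1-dimethylallyl complex under kinetic control at 0 °C to give the tertiary ether. No external base is present, and the chelated 5-OH is too weak a nucleophile to compete.

Step 4
Reactants: 5 (2S)-7-(tert-butyldimethylsilyloxy)-5-hydroxy-2-[4-(2-methylbut-3-en-2-yloxy)phenyl]chroman-4-one; 6 prenol (3-methylbut-2-en-1-ol)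
Product: 7 (2S)-7-(tert-butyldimethylsilyloxy)-2-[4-(2-methylbut-3-en-2-yloxy)phenyl]-5-(3-methylbut-2-enyloxy)chroman-4-one
Conditions: 6 (1.5 equiv), PPh3, DIAD, THF, 0 °C → rt
Reagents that add atoms: none
Why: Mitsunobu etherification; the 5-OH is the only free hydroxyl and, although chelated, is acidic enough to protonate the betaine and attack the primary oxyphosphonium carbon of prenol. The conditions are neutral, so neither the silyl ether, the tertiary allyl ether nor C2 is affected.

Step 5
Reactants: 7 (2S)-7-(tert-butyldimethylsilyloxy)-2-[4-(2-methylbut-3-en-2-yloxy)phenyl]-5-(3-methylbut-2-enyloxy)chroman-4-one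
Product: 10 (2S)-7-(tert-butyldimethylsilyloxy)-5-hydroxy-2-[4-hydroxy-3-(3-methylbut-2-enyl)phenyl]-8-(3-methylbut-2-enyl)chroman-4-one, via ring A C6 dienone 8 (not isolated), via 8-prenyl tertiary-ether phenol 9 (not isolated)
Conditions: Eu(fod)3 [trivalent europium tris(6,6,7,7,8,8,8-heptafluoro-2,2-dimethyl-3,5-octanedionate)] (15 mol %), NaHCO3 (1 equiv), PhCl, 60 → 85 °C, Ar
Reagents that add atoms: none
Why: Eu(fod)3 chelates the C4 carbonyl and the O5 ether oxygen, which weakens the O5–CH2 bond, so an aromatic Claisen [3,3] shift carries the dimethyl-substituted allyl terminus to C6, the only ortho carbon that bears hydrogen, giving dienone 8. In 8 the 1,1-dimethylallyl group sits on an sp3 carbon crowded between the europium-bound C5 carbonyl and the C7 silyloxy group and forms a 1,5-diene with the C7=C8 silyl enol ether, so a Cope [3,3] shift should move it to C8 through its primary carbon; enolisation then gives the chelated 5-hydroxy-8-prenyl arene 9. Solid NaHCO3 scavenges adventitious acid, which would otherwise enolise 8 and freeze the group at C6, cleave the tertiary ether or close chromans. On ring B the tertiary aryl ether undergoes an ordinary aromatic Claisen shift at the upper temperature; C3' and C5' are equivalent on the para-substituted ring, so either ortho carbon gives the same 3'-prenyl-4'-phenol and no regiochemical choice arises there. Both events are known reaction types, the europium-catalysed para-Claisen–Cope rearrangement of 5-O-prenylflavanones and the Claisen rearrangement of aryl 1,1-dimethylallyl ethers to ortho-prenylphenols, here run in one flask. No ring is closed and no stereocenter is created, since the sp3 carbon C6 of 8 is lost again on the Cope shift. The selectivity needed is C8 over C6 on ring A, and it is secured by chelation, by steric pressure at C6 and by the silyl group at O7, which also blocks chroman formation at C8. C2 is not involved and should survive because the medium stays neutral and aprotic.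

Step 6
Reactants: 10 (2S)-7-(tert-butyldimethylsilyloxy)-5-hydroxy-2-[4-hydroxy-3-(3-methylbut-2-enyl)phenyl]-8-(3-methylbut-2-enyl)chroman-4-one
Product: 12 (2S)-7-(tert-butyldimethylsilyloxy)-2-[3,4-dihydroxy-5-(3-methylbut-2-enyl)phenyl]-5-hydroxy-8-(3-methylbut-2-enyl)chroman-4-one, via ring B ortho-quinone 11 (not isolated)
Conditions: IBX (1.1 equiv), DMF, 0 °C → rt, dark; then aq Na2S2O4, rt
Reagents that add atoms: 2-iodoxybenzoic acid, O=C1OI(=O)(O)c2ccccc12
Why: Regioselective phenol ortho-oxygenation; the free 4'-OH binds iodine and oxygen is delivered intramolecularly to C5', the only open ortho carbon, giving ortho-quinone 11, which dithionite reduces at once to the catechol. The 5-OH is hydrogen-bonded to C4=O on an acyl-deactivated ring and should not ligate iodine, and the prenyl olefins are inert to IBX at room temperature.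

Step 7
Reactants: 12 (2S)-7-(tert-butyldimethylsilyloxy)-2-[3,4-dihydroxy-5-(3-methylbut-2-enyl)phenyl]-5-hydroxy-8-(3-methylbut-2-enyl)chroman-4-one
Product: 13 (2S)-2-[3,4-dihydroxy-5-(3-methylbut-2-enyl)phenyl]-5,7-dihydroxy-8-(3-methylbut-2-enyl)chroman-4-one
Conditions: TBAF, AcOH (1:1, 1.2 equiv), THF, 0 °C, Ar
Reagents that add atoms: none
Why: Fluoride-mediated cleavage of an aryl silyl ether; the 7-O-silyl group of this acidic phenol is labile, and acetic acid buffering keeps the medium near neutral, so ring C does not open, the catechol is not oxidised and the prenyl groups do not cyclise.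

## Compound list

1 | (2S)-naringenin, (2S)-5,7-dihydroxy-2-(4-hydroxyphenyl)chroman-4-one | O=C1C[C@@H](c2ccc(O)cc2)Oc2cc(O)cc(O)c21 | starting material
2 | (2S)-7-(tert-butyldimethylsilyloxy)-5-hydroxy-2-(4-hydroxyphenyl)chroman-4-one | Oc1ccc([C@@H]2CC(=O)c3c(O)cc(O[Si](C)(C)C(C)(C)C)cc3O2)cc1 | intermediate
3 | 2-methylbut-3-en-2-ol | C=CC(C)(C)O | starting material
4 | tert-butyl 2-methylbut-3-en-2-yl carbonate | C=CC(C)(C)OC(=O)OC(C)(C)C | intermediate
5 | (2S)-7-(tert-butyldimethylsilyloxy)-5-hydroxy-2-[4-(2-methylbut-3-en-2-yloxy)phenyl]chroman-4-one | C=CC(C)(C)Oc1ccc([C@@H]2CC(=O)c3c(O)cc(O[Si](C)(C)C(C)(C)C)cc3O2)cc1 | intermediate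
6 | prenol, 3-methylbut-2-en-1-ol | CC(C)=CCO | starting material
7 | (2S)-7-(tert-butyldimethylsilyloxy)-2-[4-(2-methylbut-3-en-2-yloxy)phenyl]-5-(3-methylbut-2-enyloxy)chroman-4-one | C=CC(C)(C)Oc1ccc([C@@H]2CC(=O)c3c(OCC=C(C)C)cc(O[Si](C)(C)C(C)(C)C)cc3O2)cc1 | intermediate
8 | (2S)-7-(tert-butyldimethylsilyloxy)-6-(2-methylbut-3-en-2-yl)-2-[4-(2-methylbut-3-en-2-yloxy)phenyl]-2,3-dihydro-4H-chromene-4,5(6H)-dione, C6 configuration undefined | C=CC(C)(C)Oc1ccc([C@@H]2CC(=O)C3=C(O2)C=C(O[Si](C)(C)C(C)(C)C)C(C(C)(C)C=C)C3=O)cc1 | intermediate
9 | (2S)-7-(tert-butyldimethylsilyloxy)-5-hydroxy-8-(3-methylbut-2-enyl)-2-[4-(2-methylbut-3-en-2-yloxy)phenyl]chroman-4-one | C=CC(C)(C)Oc1ccc([C@@H]2CC(=O)c3c(O)cc(O[Si](C)(C)C(C)(C)C)c(CC=C(C)C)c3O2)cc1 | intermediate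
10 | (2S)-7-(tert-butyldimethylsilyloxy)-5-hydroxy-2-[4-hydroxy-3-(3-methylbut-2-enyl)phenyl]-8-(3-methylbut-2-enyl)chroman-4-one | CC(C)=CCc1cc([C@@H]2CC(=O)c3c(O)cc(O[Si](C)(C)C(C)(C)C)c(CC=C(C)C)c3O2)ccc1O | intermediate
11 | (2S)-7-(tert-butyldimethylsilyloxy)-5-hydroxy-8-(3-methylbut-2-enyl)-2-[5-(3-methylbut-2-enyl)-3,4-dioxocyclohexa-1,5-dien-1-yl]chroman-4-one | CC(C)=CCC1=CC([C@@H]2CC(=O)c3c(O)cc(O[Si](C)(C)C(C)(C)C)c(CC=C(C)C)c3O2)=CC(=O)C1=O | intermediate
12 | (2S)-7-(tert-butyldimethylsilyloxy)-2-[3,4-dihydroxy-5-(3-methylbut-2-enyl)phenyl]-5-hydroxy-8-(3-methylbut-2-enyl)chroman-4-one | CC(C)=CCc1cc([C@@H]2CC(=O)c3c(O)cc(O[Si](C)(C)C(C)(C)C)c(CC=C(C)C)c3O2)cc(O)c1O | intermediate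
13 | (2S)-2-[3,4-dihydroxy-5-(3-methylbut-2-enyl)phenyl]-5,7-dihydroxy-8-(3-methylbut-2-enyl)chroman-4-one | CC(C)=CCc1cc([C@@H]2CC(=O)c3c(O)cc(O)c(CC=C(C)C)c3O2)cc(O)c1O | target

## Step count and least certain steps

Total: 7 steps. Longest linear sequence: 6 steps (1, 3, 4, 5, 6, 7); step 2 prepares the carbonate.

Step 5, the key step. The relay on ring A may stop halfway: dienone 8 can enolise before the Cope shift, which leaves a 1,1-dimethylallyl group at C6. The Lewis acid may also ionise the tertiary ring B ether with loss of the allyl unit, or the two shifts may need such different temperatures that prolonged heating leads to cyclisation of the new prenylphenol. The fallback separates the two events. Phenol 5 is heated without Lewis acid (toluene or DMF, 110–120 °C) so that only the ring B Claisen shift occurs, giving 7-O-silyl-3'-prenylnaringenin F1. Its 4'-OH is silylated (TBSCl, imidazole) to the bis-silyl ether F2. Mitsunobu reaction with 6 gives the 5-O-prenyl ether F3. Eu(fod)3 with NaHCO3 then acts on ring A alone, on the substrate class for which the para-Claisen–Cope relay is established, giving the 8,3'-diprenyl bis-silyl ether F4. Buffered TBAF removes both silyl groups to give 8,3'-diprenylnaringenin F5. IBX then converts F5 through the ortho-quinone F6, reduced by Na2S2O4, into 13. The 7-OH set free in F5 belongs to an electron-poor vinylogous acid and should resist the oxidant.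

Step 6. The ortho-quinone may tautomerise toward a quinone methide through the C2–H or the prenyl CH2, which would scramble C2 or lead to a chromene, and the oxidant may attack ring A. The fallback avoids the quinone oxidation level. Phenol 10 is ortho-formylated at C5' (MgCl2, Et3N, paraformaldehyde, MeCN) to the salicylaldehyde F7. Dakin oxidation with H2O2 under weakly basic buffering gives the aryl formate F8, which hydrolyses in the same medium to 12. The enantiomeric purity is checked after this sequence, because it is mildly basic.

Step 3. Regiocontrol of the allylic substitution may be lost: the phenoxide may attack the primary terminus, or the tertiary ether may re-ionise on the catalyst and equilibrate to the linear 4'-O-prenyl ether. The fallback builds the tertiary carbon–oxygen bond where this ambiguity cannot arise. Phenol 2 is alkylated with 3-chloro-3-methylbut-1-yne (DBU, catalytic CuCl2, MeCN, 0 °C) to the 1,1-dimethylpropargyl ether F9. Semi-hydrogenation of F9 (H2, Pd/CaCO3 poisoned with Pb(OAc)2, quinoline, EtOAc) gives 5. The exposure to amidine base is kept short and cold, and the enantiomeric purity is checked.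

Step 1. Site selectivity may be poor: silylation may also occur at O4' or twice, or the silyl group may migrate. The fallback fixes O7 through a known selective deacylation. Naringenin 1 is peracetylated (Ac2O, pyridine) to the triacetate F10. The most labile 7-acetate is removed with thiophenol and imidazole in NMP at 0 °C to give the 4',5-diacetate F11. Its free 7-OH is silylated to the 7-O-silyl diacetate F12, and the two aryl acetates are cleaved under neutral conditions (NH4OAc, aqueous MeOH) to give 2.

## Further compounds

F1 | step 5 | (2S)-7-(tert-butyldimethylsilyloxy)-5-hydroxy-2-[4-hydroxy-3-(3-methylbut-2-enyl)phenyl]chroman-4-one | CC(C)=CCc1cc([C@@H]2CC(=O)c3c(O)cc(O[Si](C)(C)C(C)(C)C)cc3O2)ccc1O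
F2 | step 5 | (2S)-7-(tert-butyldimethylsilyloxy)-2-[4-(tert-butyldimethylsilyloxy)-3-(3-methylbut-2-enyl)phenyl]-5-hydroxychroman-4-one | CC(C)=CCc1cc([C@@H]2CC(=O)c3c(O)cc(O[Si](C)(C)C(C)(C)C)cc3O2)ccc1O[Si](C)(C)C(C)(C)C
F3 | step 5 | (2S)-7-(tert-butyldimethylsilyloxy)-2-[4-(tert-butyldimethylsilyloxy)-3-(3-methylbut-2-enyl)phenyl]-5-(3-methylbut-2-enyloxy)chroman-4-one | CC(C)=CCc1cc([C@@H]2CC(=O)c3c(OCC=C(C)C)cc(O[Si](C)(C)C(C)(C)C)cc3O2)ccc1O[Si](C)(C)C(C)(C)C
F4 | step 5 | (2S)-7-(tert-butyldimethylsilyloxy)-2-[4-(tert-butyldimethylsilyloxy)-3-(3-methylbut-2-enyl)phenyl]-5-hydroxy-8-(3-methylbut-2-enyl)chroman-4-one | CC(C)=CCc1cc([C@@H]2CC(=O)c3c(O)cc(O[Si](C)(C)C(C)(C)C)c(CC=C(C)C)c3O2)ccc1O[Si](C)(C)C(C)(C)C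
F5 | step 5 | (2S)-5,7-dihydroxy-2-[4-hydroxy-3-(3-methylbut-2-enyl)phenyl]-8-(3-methylbut-2-enyl)chroman-4-one | CC(C)=CCc1cc([C@@H]2CC(=O)c3c(O)cc(O)c(CC=C(C)C)c3O2)ccc1O
F6 | step 5 | (2S)-5,7-dihydroxy-8-(3-methylbut-2-enyl)-2-[5-(3-methylbut-2-enyl)-3,4-dioxocyclohexa-1,5-dien-1-yl]chroman-4-one | CC(C)=CCC1=CC([C@@H]2CC(=O)c3c(O)cc(O)c(CC=C(C)C)c3O2)=CC(=O)C1=O
F7 | step 6 | (2S)-7-(tert-butyldimethylsilyloxy)-2-[3-formyl-4-hydroxy-5-(3-methylbut-2-enyl)phenyl]-5-hydroxy-8-(3-methylbut-2-enyl)chroman-4-one | CC(C)=CCc1cc([C@@H]2CC(=O)c3c(O)cc(O[Si](C)(C)C(C)(C)C)c(CC=C(C)C)c3O2)cc(C=O)c1O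
F8 | step 6 | (2S)-7-(tert-butyldimethylsilyloxy)-2-[3-formyloxy-4-hydroxy-5-(3-methylbut-2-enyl)phenyl]-5-hydroxy-8-(3-methylbut-2-enyl)chroman-4-one | CC(C)=CCc1cc([C@@H]2CC(=O)c3c(O)cc(O[Si](C)(C)C(C)(C)C)c(CC=C(C)C)c3O2)cc(OC=O)c1O
F9 | step 3 | (2S)-7-(tert-butyldimethylsilyloxy)-5-hydroxy-2-[4-(2-methylbut-3-yn-2-yloxy)phenyl]chroman-4-one | C#CC(C)(C)Oc1ccc([C@@H]2CC(=O)c3c(O)cc(O[Si](C)(C)C(C)(C)C)cc3O2)cc1
F10 | step 1 | (2S)-naringenin 4',5,7-triacetate | CC(=O)Oc1ccc([C@@H]2CC(=O)c3c(OC(C)=O)cc(OC(C)=O)cc3O2)cc1
F11 | step 1 | (2S)-naringenin 4',5-diacetate | CC(=O)Oc1ccc([C@@H]2CC(=O)c3c(OC(C)=O)cc(O)cc3O2)cc1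
F12 | step 1 | (2S)-7-O-(tert-butyldimethylsilyl)naringenin 4',5-diacetate | CC(=O)Oc1ccc([C@@H]2CC(=O)c3c(OC(C)=O)cc(O[Si](C)(C)C(C)(C)C)cc3O2)cc1
A1 | alternative 1 | (2S,4S)-4-methoxy-5,7-bis(methoxymethoxy)-2-[3,4-bis(methoxymethoxy)-5-(3-methylbut-2-enyl)phenyl]-8-(3-methylbut-2-enyl)chromane | CC(C)=CCc1cc([C@@H]2C[C@H](OC)c3c(OCOC)cc(OCOC)c(CC=C(C)C)c3O2)cc(OCOC)c1OCOC
A2 | alternative 1 | 2-(dimethoxymethyl)-3,5-bis(methoxymethoxy)-6-(3-methylbut-2-enyl)phenol | COC(OC)c1c(OCOC)cc(OCOC)c(CC=C(C)C)c1O
A3 | alternative 1 | 5-ethenyl-1,2-bis(methoxymethoxy)-3-(3-methylbut-2-enyl)benzene | C=Cc1cc(CC=C(C)C)c(OCOC)c(OCOC)c1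
A4 | alternative 2 | (2S)-5,7-bis(tert-butyldimethylsilyloxy)-2-[3,4-bis(tert-butyldimethylsilyloxy)-5-(3-methylbut-2-enyl)phenyl]-8-(3-methylbut-2-enyl)chroman-4-one | CC(C)=CCc1cc([C@@H]2CC(=O)c3c(O[Si](C)(C)C(C)(C)C)cc(O[Si](C)(C)C(C)(C)C)c(CC=C(C)C)c3O2)cc(O[Si](C)(C)C(C)(C)C)c1O[Si](C)(C)C(C)(C)C
A5 | alternative 2 | (3S)-3-[3,4-bis(tert-butyldimethylsilyloxy)-5-(3-methylbut-2-enyl)phenyl]-3-[3,5-bis(tert-butyldimethylsilyloxy)-2-(3-methylbut-2-enyl)phenoxy]propanoic acid | CC(C)=CCc1cc([C@H](CC(=O)O)Oc2cc(O[Si](C)(C)C(C)(C)C)cc(O[Si](C)(C)C(C)(C)C)c2CC=C(C)C)cc(O[Si](C)(C)C(C)(C)C)c1O[Si](C)(C)C(C)(C)C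
A6 | alternative 3 | (2S)-5-hydroxy-2-[3,4-bis(methoxymethoxy)-5-(3-methylbut-2-enyl)phenyl]-8-(3-methylbut-2-enyl)-7-(triisopropylsilyloxy)chroman-4-one | CC(C)=CCc1cc([C@@H]2CC(=O)c3c(O)cc(O[Si](C(C)C)(C(C)C)C(C)C)c(CC=C(C)C)c3O2)cc(OCOC)c1OCOC
A7 | alternative 3 | (2S)-6-(2-diazo-5-methylhex-4-enoyl)-2-[3,4-bis(methoxymethoxy)-5-(3-methylbut-2-enyl)phenyl]-2,3-dihydro-4H-pyran-4-one | CC(C)=CCC(=[N+]=[N-])C(=O)C1=CC(=O)C[C@@H](c2cc(CC=C(C)C)c(OCOC)c(OCOC)c2)O1
A8 | alternative 3 | ethynyloxy(triisopropyl)silane | C#CO[Si](C(C)C)(C(C)C)C(C)C
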